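The constants to start from are the first-order constants of substrate decay, each read as the logarithm of charged over remaining substrate, divided by time.

| flask | substrate | acid | remark | time |
|---|---|---|---|---|
| ochre | 25 mM | 0.050 mM | run made earlier |  |
| teal | 25 mM | 0.11 mM | run made earlier |  |
| flask | 25 mM | 0.0750 mM |  | 3.0 min |

| run | time / min | substrate / % | target / % |
|---|---|---|---|
| ochre | 0.667 | 66.9 | 26.3 |
| ochre | 1.33 | 43.5 | 32.5 |
| ochre | 2.00 | 30.3 | 27.1 |
| ochre | 2.50 | 21.7 | 23.6 |
| ochre | 3.00 | 16.6 | 21.7 |
| ochre | 4.00 | 9.0 | 15.0 |
| teal | 0.667 | 46.5 | 38.3 |
| teal | 1.33 | 22.4 | 33.9 |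
| teal | 2.00 | 8.1 | 24.1 |
| teal | 2.50 | 6.0 | 18.5 |
| teal | 3.00 | 2.7 | 16.2 |
| teal | 4.00 | 1.0 | 9.7 |

(each reading ± 1 percentage point)

- acid is the free proton; pH is minus the decimal logarithm of its molar concentration
- what was read earlier has a scatter of 1 percentage point, one standard deviation
- what may be going on: substrate + acid -> weak acid + acid + target; weak acid <-> conjugate base + acid; substrate -> weak acid + target; weak acid + target -> side product; target -> over-reaction product

* part of the substrate that has reacted at 3.0 min
* pH of the solution at 3.0 min

The ochre run reads 0.603 min⁻¹ at 0.667 min and 0.602 min⁻¹ at 4.00 min. With the constant this steady, the decay in the ochre run reads as pseudo-first-order, which indicates that [acid] stays near its charge there. The pH of the flask is then taken from its charged 0.0750 mM.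

The teal run reads 1.15 min⁻¹ at 0.667 min. The bench rule sets the constant proportional to [acid] and gives the flask 0.904 min⁻¹. That rule stops being exact between these runs: the constants differ by a factor of 1.91, less than the factor of 2.20 in [acid]. A straight line through both readings leaves an intercept of 0.148 min⁻¹ at zero [acid].

On that line the flask has 0.830 min⁻¹, a half-life of 0.835 min, and 3.59 half-lives in 3.0 min. This count of half-lives, time over half-life at the given [acid], is the quantity used from here on. Raising 0.5 to that count gives an estimate of 8.29% of the substrate remaining in the flask, and so of 91.7% reacted.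

The forecast gives 92% and pH 4.11, with the words “the free proton barely changes as weak acid forms”. The flask gives 92.2% and pH 4.12.

    substrate + acid → weak acid + acid + target (k = 160 M⁻¹ s⁻¹)
    weak acid ⇌ conjugate base + acid, settled at all times (K = 5.00 × 10⁻⁹ M)
    substrate → weak acid + target (k = 0.00210 s⁻¹)
    weak acid + target → side product (k = 1.80 M⁻¹ s⁻¹)
    target → over-reaction product (k = 0.00140 s⁻¹)

The 7.8% of substrate left in the flask amounts to 3.68 half-lives, against the 3.59 counted. At 0.728 min the flask made target 1.33 times as fast as it used it up. At 3.00 min, with 7.79% of substrate present, target was made at 0.478 of the rate of its use, and side product stood at 67.3%. The same half-life puts the reading at 50 s at 0.998 half-lives, leaving 50.1%; that neighbour flask holds 49% of substrate.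

The readings are simulated on assumed constants, noise included.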